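## Retrosynthetic overview

1. The C8 quaternary centre is made last, by catalyst-controlled dearomative C-prenylation of an 8-(cyclobutylmethyl)-5,7-dihydroxychromanone acid.
2. The aryl–CH2–cyclobutane bond comes from reductive alkylation of the only free aromatic CH with a cis-cyclobutane aldehyde cut out of (−)-verbenone; the four-membered ring is bought, not built.
3. The octanoic acid arm is released by saponification of a 4-pentyl-3,4-dihydrocoumarin lactone.
4. Key step: both heterocycles (dihydropyranone and lactone) are closed in one flask on acyclic 2-tigloylphloroglucinol with oct-2-ynal, by an organocatalytic relay that also sets three stereocentres.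
5. Ring order: benzene ring bought, then dihydropyranone, then lactone (same operation), lactone opened, carbocycle dearomatised.

Assumption: the facial sense of two of the three catalyst-controlled events (quinine, the Trost ligand) is taken from their closest published uses; if one proves opposite, the mirror-image catalyst (quinidine in place of quinine) is used and nothing else changes. For the triazolium carbene, the sense of induction is to be established on the first run. Compound 9 is used in enantiopure grade.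

## Route

Step 1
Reactants: 1 phloroglucinol; 2 tigloyl chloride
Product: 3 (E)-2-methyl-1-(2,4,6-trihydroxyphenyl)but-2-en-1-one
Conditions: AlCl3 (3.5 equiv), PhNO2, 0 °C to rt; cold 1 M HCl
Reagents that add atoms: none
Why: Friedel–Crafts C-acylation of the threefold-symmetric, very electron-rich arene stops after one acylation because the chelated aryl ketone is deactivated, and under Lewis-acidic, base-free conditions the enone is not cyclised, so no stereocentre is formed yet.

Step 2
Reactants: 3 (E)-2-methyl-1-(2,4,6-trihydroxyphenyl)but-2-en-1-one; 4 oct-2-ynal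
Product: 7 (2R,3R,6S)-5-hydroxy-2,3-dimethyl-6-pentyl-2,3,6,7-tetrahydropyrano[3,2-g]chromene-4,8-dione, via cis-chromanone 5 (not isolated), via cis-lactone 6 (not isolated)
Conditions: (−)-quinine (10 mol%), PhCl, 15 °C; then 4 (1.3 equiv), cis-2-mesityl-5a,10b-dihydro-4H,6H-indeno[2,1-b][1,2,4]triazolo[4,3-d][1,4]oxazin-2-ium chloride (10 mol%, one enantiomer, selected for the 6S product), 40 °C; then MgI2 (0.5 equiv), Et3N (2 equiv), rt
Reagents that add atoms: none
Why: Proposed new method: a three-stage relay in one flask, in which (a) quinine acts as a chiral Brønsted base for the 6-endo oxa-Michael addition of one of the two equivalent ortho-hydroxyls to the tigloyl group, setting C2 as R and giving the kinetic cis-2,3 product 5 (closest known: cinchona-alkaloid-catalysed intramolecular oxa-Michael addition of o-tigloylphenols); (b) the carbene turns the ynal by internal redox into an (E)-α,β-unsaturated acyl azolium that is attacked by the free 7-OH, undergoes a Coates–Claisen-type [3,3] shift to C6 and lactonises on O7, the aminoindanol backbone shielding one face so that the pentyl-bearing centre is set as S, with C6 preferred over C8 because the chelated 5-OH/C4=O unit localises double-bond character in C6–C7 (closest known: carbene-catalysed [3+3] annulation of ynals with naphthols and other stable enols); and (c) soft enolisation by MgI2/Et3N epimerises only C3 to the diequatorial trans isomer (3R).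

Step 3
Reactants: 7 (2R,3R,6S)-5-hydroxy-2,3-dimethyl-6-pentyl-2,3,6,7-tetrahydropyrano[3,2-g]chromene-4,8-dione
Product: 8 (3S)-3-[(2R,3R)-5,7-dihydroxy-2,3-dimethyl-4-oxochroman-6-yl]octanoic acid
Conditions: LiOH·H2O (4 equiv), THF/H2O 3:1, 0 °C, 1 h; 1 M HCl to pH 3–4 at 0 °C; used at once
Reagents that add atoms: water, O
Why: Saponification of the aryl ester (lactone) is fast at 0 °C, while the polyphenoxide formed resists enolisation at C3 and retro-oxa-Michael opening, so all three stereocentres are kept and the free 7-OH needed next is unmasked.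

Step 4
Reactants: 9 (1S,5S)-(−)-verbenone
Product: 10 (1S,3R)-3-acetyl-2,2-dimethylcyclobutane-1-carboxylic acid (cis-pinononic acid)
Conditions: RuCl3·xH2O (2 mol%), NaIO4 (4.2 equiv), CH2Cl2/MeCN/H2O 2:2:3, rt
Reagents that add atoms: sodium periodate, [Na+].[O-]I(=O)(=O)=O; water, O
Why: RuO4 generated catalytically cleaves the enone C=C and the resulting α-keto acid loses one carbon as CO2, leaving the cis-1,3-disubstituted cyclobutane with both ring stereocentres untouched under the acidic oxidative conditions (oxidative alkene cleavage).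

Step 5
Reactants: 10 (1S,3R)-3-acetyl-2,2-dimethylcyclobutane-1-carboxylic acid
Product: 11 (1S,3S)-2,2-dimethyl-3-(prop-1-en-2-yl)cyclobutane-1-carboxylic acid
Conditions: Ph3PCH3Br (2.5 equiv), KOtBu (3.5 equiv), THF, 0 °C to rt; aq. NaHSO4
Reagents that add atoms: methyltriphenylphosphonium bromide, C[P+](c1ccccc1)(c1ccccc1)c1ccccc1.[Br-]
Why: Wittig methylenation of the methyl ketone proceeds on the potassium carboxylate, and any competing deprotonation occurs at the unhindered acetyl CH3, not at the ring CH, so the cis configuration is retained (the descriptor at C3 changes only through priority).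

Step 6
Reactants: 11 (1S,3S)-2,2-dimethyl-3-(prop-1-en-2-yl)cyclobutane-1-carboxylic acid
Product: 13 (1S,3S)-2,2-dimethyl-3-(prop-1-en-2-yl)cyclobutane-1-carbaldehyde, via acyl imidazolide 12 (not isolated)
Conditions: 1,1'-carbonyldiimidazole (1.1 equiv), CH2Cl2, rt; then i-Bu2AlH (2.1 equiv), −78 °C; aq. tartaric acid
Reagents that add atoms: none
Why: The acyl imidazolide is reduced by i-Bu2AlH at −78 °C to a stable tetrahedral aluminate that gives the aldehyde only on work-up, which avoids over-reduction, strong acid (isopropenyl group) and base (α-centre), so the cis configuration is retained.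

Step 7
Reactants: 8 (3S)-3-[(2R,3R)-5,7-dihydroxy-2,3-dimethyl-4-oxochroman-6-yl]octanoic acid; 13 (1S,3S)-2,2-dimethyl-3-(prop-1-en-2-yl)cyclobutane-1-carbaldehyde
Product: 14 (3S)-3-[(2R,3R)-8-{[(1R,3S)-2,2-dimethyl-3-(prop-1-en-2-yl)cyclobutyl]methyl}-5,7-dihydroxy-2,3-dimethyl-4-oxochroman-6-yl]octanoic acid
Conditions: L-proline (20 mol%), Hantzsch ester (1.5 equiv), EtOH/CH2Cl2, rt to 40 °C
Reagents that add atoms: none
Why: Three-component reductive alkylation: the proline iminium of 13 is attacked by C8, the only free aromatic carbon (ortho to 7-OH, para to 5-OH), loss of proline gives an ortho-quinone methide, and hydride transfer from the Hantzsch ester gives the ArCH2 group; no stereocentre is formed and the cyclobutane centres are carried through (1R,3S by priority change only).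

Step 8
Reactants: 14 (3S)-3-[(2R,3R)-8-{[(1R,3S)-2,2-dimethyl-3-(prop-1-en-2-yl)cyclobutyl]methyl}-5,7-dihydroxy-2,3-dimethyl-4-oxochroman-6-yl]octanoic acid; 15 prenyl acetate
Product: 16 (3S)-3-[(2R,3R,8R)-8-{[(1R,3S)-2,2-dimethyl-3-(prop-1-en-2-yl)cyclobutyl]methyl}-5-hydroxy-2,3-dimethyl-8-(3-methylbut-2-en-1-yl)-4,7-dioxo-3,4,7,8-tetrahydro-2H-chromen-6-yl]octanoic acid
Conditions: Pd2(dba)3·CHCl3 (2.5 mol%), (R,R)-DACH-phenyl Trost ligand (7.5 mol%), 15 (1.2 equiv), Cs2CO3 (2.2 equiv), THF, 0 °C to rt; aq. citric acid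
Reagents that add atoms: none
Why: Proposed new method: the caesium 7-phenoxide (the most acidic OH, para to the ketone) attacks the cationic π-prenyl complex formed from zerovalent palladium through C8; O-prenylation of phenoxide or carboxylate is reversible under the catalyst whereas C–C formation is not, attack goes to the CH2 terminus of the prenyl unit because a quaternary centre is being made, C6 is disfavoured because it carries a branched secondary alkyl group, and the chiral pocket of the ligand selects the face of C8 to give R (closest known: Tsuji–Trost dearomative C-allylation and C-prenylation of acylphloroglucinols, palladium-catalysed asymmetric allylic dearomatisation of naphthols and asymmetric prenylation of oxindoles).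

## Compound list

1 | phloroglucinol (benzene-1,3,5-triol) | Oc1cc(O)cc(O)c1 | starting material
2 | tigloyl chloride, (E)-2-methylbut-2-enoyl chloride | C/C=C(\C)C(=O)Cl | starting material
3 | (E)-2-methyl-1-(2,4,6-trihydroxyphenyl)but-2-en-1-one | C/C=C(\C)C(=O)c1c(O)cc(O)cc1O | intermediate
4 | oct-2-ynal | CCCCCC#CC=O | starting material
5 | (2R,3S)-5,7-dihydroxy-2,3-dimethylchroman-4-one (cis-chromanone) | Oc1cc(O)c2c(c1)O[C@H](C)[C@H](C)C2=O | intermediate
6 | (2R,3S,6S)-5-hydroxy-2,3-dimethyl-6-pentyl-2,3,6,7-tetrahydropyrano[3,2-g]chromene-4,8-dione (cis-lactone) | CCCCC[C@H]1CC(=O)Oc2cc3O[C@H](C)[C@H](C)C(=O)c3c(O)c21 | intermediate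
7 | (2R,3R,6S)-5-hydroxy-2,3-dimethyl-6-pentyl-2,3,6,7-tetrahydropyrano[3,2-g]chromene-4,8-dione (linear tricycle: trans-2,3-dimethylchromanone fused to a 4-pentyl-dihydrocoumarin lactone closed on O7) | CCCCC[C@H]1CC(=O)Oc2cc3O[C@H](C)[C@@H](C)C(=O)c3c(O)c21 | intermediate
8 | (3S)-3-[(2R,3R)-5,7-dihydroxy-2,3-dimethyl-4-oxochroman-6-yl]octanoic acid | CCCCC[C@@H](CC(=O)O)c1c(O)cc2O[C@H](C)[C@@H](C)C(=O)c2c1O | intermediate
9 | (1S,5S)-(−)-verbenone, (1S,5S)-4,6,6-trimethylbicyclo[3.1.1]hept-3-en-2-one | CC1=CC(=O)[C@H]2C[C@@H]1C2(C)C | starting material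
10 | (1S,3R)-3-acetyl-2,2-dimethylcyclobutane-1-carboxylic acid (cis) | CC(=O)[C@@H]1C[C@H](C(=O)O)C1(C)C | intermediate
11 | (1S,3S)-2,2-dimethyl-3-(prop-1-en-2-yl)cyclobutane-1-carboxylic acid (cis) | C=C(C)[C@@H]1C[C@H](C(=O)O)C1(C)C | intermediate
12 | [(1S,3S)-2,2-dimethyl-3-(prop-1-en-2-yl)cyclobutyl](1H-imidazol-1-yl)methanone (acyl imidazolide) | C=C(C)[C@@H]1C[C@H](C(=O)n2ccnc2)C1(C)C | intermediate
13 | (1S,3S)-2,2-dimethyl-3-(prop-1-en-2-yl)cyclobutane-1-carbaldehyde (cis) | C=C(C)[C@@H]1C[C@H](C=O)C1(C)C | intermediate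
14 | (3S)-3-[(2R,3R)-8-{[(1R,3S)-2,2-dimethyl-3-(prop-1-en-2-yl)cyclobutyl]methyl}-5,7-dihydroxy-2,3-dimethyl-4-oxochroman-6-yl]octanoic acid | CCCCC[C@@H](CC(=O)O)c1c(O)c(C[C@H]2C[C@@H](C(C)=C)C2(C)C)c2O[C@H](C)[C@@H](C)C(=O)c2c1O | intermediate
15 | prenyl acetate, 3-methylbut-2-en-1-yl acetate | CC(C)=CCOC(C)=O | starting material
16 | (3S)-3-[(2R,3R,8R)-8-{[(1R,3S)-2,2-dimethyl-3-(prop-1-en-2-yl)cyclobutyl]methyl}-5-hydroxy-2,3-dimethyl-8-(3-methylbut-2-en-1-yl)-4,7-dioxo-3,4,7,8-tetrahydro-2H-chromen-6-yl]octanoic acid (CNP0208815.1) | C=C(C)[C@@H]1C[C@H](C[C@@]2(CC=C(C)C)C(=O)C([C@@H](CCCCC)CC(=O)O)=C(O)C3=C2O[C@H](C)[C@@H](C)C3=O)C1(C)C | target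

## Step count and risks

Total steps: 8 (steps 1–3 and 4–6 are two branches joined in step 7).
Longest linear sequence: 5 steps (1, 2, 3, 7, 8 from phloroglucinol; equally 4, 5, 6, 7, 8 from verbenone).

Steps most likely to fail:

Step 2. The risks are the site of C–C bond formation in the carbene stage (C6 wanted, C8 would give the angular isomer), interference between the two organocatalysts, and the level of enantiocontrol of either stage on this substrate. Lactonisation on O5 instead of O7 would not matter, since both lactones give 8 in step 3. The fallback sets out from 1 and 2 and comes back at 8, building the rings one at a time with the regiochemistry known for 5,7-dihydroxy-4-alkylcoumarins. Pechmann condensation of 1 with ethyl 3-oxooctanoate in MsOH gives 5,7-dihydroxy-4-pentyl-2H-chromen-2-one F1. AlCl3-mediated Friedel–Crafts acylation with 2 goes to C8 and gives 5,7-dihydroxy-8-[(E)-2-methylbut-2-enoyl]-4-pentyl-2H-chromen-2-one F2. Quinine-catalysed oxa-Michael closure followed by MgI2/Et3N epimerisation gives the angular (8R,9R)-5-hydroxy-8,9-dimethyl-4-pentyl-8,9-dihydro-2H,10H-pyrano[2,3-f]chromene-2,10-dione F3. Copper hydride conjugate reduction of the coumarin C3=C4 bond (Cu(OAc)2·H2O, (R)-DTBM-SEGPHOS, (EtO)2MeSiH, t-BuOH) sets the pentyl-bearing centre and gives (4S,8R,9R)-5-hydroxy-8,9-dimethyl-4-pentyl-3,4,8,9-tetrahydro-2H,10H-pyrano[2,3-f]chromene-2,10-dione F4. LiOH then opens the lactone to 8.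

Step 7. The risks are a sluggish condensation of the hindered α-branched aldehyde, partial cis-to-trans epimerisation of 13 through its enamine, and capture of the ortho-quinone methide by the cis-isopropenyl group in an intramolecular hetero-Diels–Alder reaction. The fallback sets out from 7 and 11 and comes back at 14, replacing the condensation by a cross-coupling. NIS iodinates 7 at its only free aromatic position to give (2R,3R,6S)-5-hydroxy-10-iodo-2,3-dimethyl-6-pentyl-2,3,6,7-tetrahydropyrano[3,2-g]chromene-4,8-dione F5. LiAlH4 reduces 11 to [(1S,3S)-2,2-dimethyl-3-(prop-1-en-2-yl)cyclobutyl]methanol F6, and I2/PPh3/imidazole converts it into (1S,3S)-1-(iodomethyl)-2,2-dimethyl-3-(prop-1-en-2-yl)cyclobutane F7. Nickel-catalysed reductive cross-electrophile coupling of F5 with F7 (NiI2, 4,4'-di-tert-butyl-2,2'-bipyridine, Zn dust, DMA) gives (2R,3R,6S)-10-{[(1R,3S)-2,2-dimethyl-3-(prop-1-en-2-yl)cyclobutyl]methyl}-5-hydroxy-2,3-dimethyl-6-pentyl-2,3,6,7-tetrahydropyrano[3,2-g]chromene-4,8-dione F8. LiOH opens the lactone to 14.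

Step 8. The risks are insufficient facial control at C8 by the ligand against the three existing remote stereocentres, competing attack at C6, and reverse-prenyl (branched) attack. The fallback sets out from 14 and comes back at 16, replacing the ionic C-allylation by a sigmatropic one without catalyst control. Pd(PPh3)4 with methyl 2-methylbut-3-en-2-yl carbonate at 0 °C etherifies the free 7-OH selectively to give (3S)-3-[(2R,3R)-8-{[(1R,3S)-2,2-dimethyl-3-(prop-1-en-2-yl)cyclobutyl]methyl}-5-hydroxy-2,3-dimethyl-7-[(2-methylbut-3-en-2-yl)oxy]-4-oxochroman-6-yl]octanoic acid F9. Heating in toluene (or Eu(fod)3 at rt) triggers a dearomative ortho-Claisen rearrangement that delivers the n-prenyl group to C8. This gives 16 together with its C8 epimer, (3S)-3-[(2R,3R,8S)-8-{[(1R,3S)-2,2-dimethyl-3-(prop-1-en-2-yl)cyclobutyl]methyl}-5-hydroxy-2,3-dimethyl-8-(3-methylbut-2-en-1-yl)-4,7-dioxo-3,4,7,8-tetrahydro-2H-chromen-6-yl]octanoic acid F10, and the two are separated by preparative HPLC.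

## Further compounds

F1 | step 2 | 5,7-dihydroxy-4-pentyl-2H-chromen-2-one | CCCCCc1cc(=O)oc2cc(O)cc(O)c12
F2 | step 2 | 5,7-dihydroxy-8-[(E)-2-methylbut-2-enoyl]-4-pentyl-2H-chromen-2-one | CCCCCc1cc(=O)oc2c(C(=O)/C(C)=C/C)c(O)cc(O)c12
F3 | step 2 | (8R,9R)-5-hydroxy-8,9-dimethyl-4-pentyl-8,9-dihydro-2H,10H-pyrano[2,3-f]chromene-2,10-dione | CCCCCc1cc(=O)oc2c1c(O)cc1O[C@H](C)[C@@H](C)C(=O)c12
F4 | step 2 | (4S,8R,9R)-5-hydroxy-8,9-dimethyl-4-pentyl-3,4,8,9-tetrahydro-2H,10H-pyrano[2,3-f]chromene-2,10-dione | CCCCC[C@H]1CC(=O)Oc2c1c(O)cc1O[C@H](C)[C@@H](C)C(=O)c12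
F5 | step 7 | (2R,3R,6S)-5-hydroxy-10-iodo-2,3-dimethyl-6-pentyl-2,3,6,7-tetrahydropyrano[3,2-g]chromene-4,8-dione | CCCCC[C@H]1CC(=O)Oc2c(I)c3O[C@H](C)[C@@H](C)C(=O)c3c(O)c21
F6 | step 7 | [(1S,3S)-2,2-dimethyl-3-(prop-1-en-2-yl)cyclobutyl]methanol | C=C(C)[C@@H]1C[C@H](CO)C1(C)C
F7 | step 7 | (1S,3S)-1-(iodomethyl)-2,2-dimethyl-3-(prop-1-en-2-yl)cyclobutane | C=C(C)[C@@H]1C[C@H](CI)C1(C)C
F8 | step 7 | (2R,3R,6S)-10-{[(1R,3S)-2,2-dimethyl-3-(prop-1-en-2-yl)cyclobutyl]methyl}-5-hydroxy-2,3-dimethyl-6-pentyl-2,3,6,7-tetrahydropyrano[3,2-g]chromene-4,8-dione | CCCCC[C@H]1CC(=O)Oc2c(C[C@H]3C[C@@H](C(C)=C)C3(C)C)c3O[C@H](C)[C@@H](C)C(=O)c3c(O)c21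
F9 | step 8 | (3S)-3-[(2R,3R)-8-{[(1R,3S)-2,2-dimethyl-3-(prop-1-en-2-yl)cyclobutyl]methyl}-5-hydroxy-2,3-dimethyl-7-[(2-methylbut-3-en-2-yl)oxy]-4-oxochroman-6-yl]octanoic acid | CCCCC[C@@H](CC(=O)O)c1c(OC(C)(C)C=C)c(C[C@H]2C[C@@H](C(C)=C)C2(C)C)c2O[C@H](C)[C@@H](C)C(=O)c2c1O
F10 | step 8 | (3S)-3-[(2R,3R,8S)-8-{[(1R,3S)-2,2-dimethyl-3-(prop-1-en-2-yl)cyclobutyl]methyl}-5-hydroxy-2,3-dimethyl-8-(3-methylbut-2-en-1-yl)-4,7-dioxo-3,4,7,8-tetrahydro-2H-chromen-6-yl]octanoic acid | C=C(C)[C@@H]1C[C@H](C[C@]2(CC=C(C)C)C(=O)C([C@@H](CCCCC)CC(=O)O)=C(O)C3=C2O[C@H](C)[C@@H](C)C3=O)C1(C)C
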